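The question is what stands after 1.5 min. I start from the J still unspent, since J.Z, G and L share what has gone from it.

J 0.12 M (fed, over 5.0 s); X 0.216 M; time 1.5 min; volume of the second phase over the first 0.25

- the J.Z standing at 1.5 min, as a percentage of the J charged
- the G standing at 1.5 min, as a percentage of the J charged
- the L standing at 1.5 min, as a percentage of the J charged
- amount of J.Z if the flask were left three thousand times as long, in percent of the J charged

    Z ⇌ X, rate k1*([Z] - [X]/K1) per volume of the first phase (K1 = 0.40, k1 = 0.012 s⁻¹)
    J.Z ⇌ L (K2 = 0.60, k2 = 0.020 s⁻¹)
    J + Z → J.Z (k3 = 0.084 M⁻¹ s⁻¹)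
    J.Z → G (k4 = 0.052 s⁻¹)
    J.Z ⇌ E, rate k5*([J.Z] - [E]/K5) per volume of the first phase (K5 = 0.29, k5 = 1.2 s⁻¹)

- amounts and yields of J.Z count E too
- in the second phase: X, E; everything else is in the first
- charges count per volume of the first phase; a concentration in a rate is the amount of a species over the volume of its own phase; every rate counts per litre of the first phase
- run time (flask): 1.5 min

I count in charges of J and look for what I can freeze, the reagent pool, Z plus X together. Each charge of J spent takes one charge from it.

| J spent, charges | pool left, charges | Z, charges | rate constant of J |
|---|---|---|---|
| 0 | 1.80 | 1.64 | 0.990 min⁻¹ |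
| 0.5 | 1.30 | 1.18 | 0.715 min⁻¹ |
| 1 | 0.800 | 0.727 | 0.440 min⁻¹ |

The Z column is the pool column times 90.9%, the equilibrium share of Z. I may use that share because transfer relaxes with a half-life of 0.0875 min, short against 1.5 min.

The last row still shows pool left, so J is the limiting reagent. Down the table the rate constant falls from the first row to the last, so I take the middle row and freeze it. The frozen rate constant, the pseudo-first-order constant of J with Z held at its value when half the charge is spent, is 0.715 min⁻¹.

That leaves 34.2% of the J at 1.5 min. I expect G to take more of the rest than L, because J.Z has a half-life of 0.22 min towards G against 0.58 min towards L. Over the long run I expect J.Z to drain into G.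

The forecast gives 10.1% J.Z, 48.4% G, 6.3% L and 0% for the long run, with this ground for the spending of J: “Treating J + Z as second order”. Its figures leave 35.2% for J, a little above my 34.2%.

The flask gives 10.1% J.Z, 48.4% G, 6.26% L and 0% for the long run, as the forecast says. With the J held, the L of this flask moves by 5 points once X comes down to 0.0301 M. Its J stands at 35.3% of the charge at 1.50 min, against my 34.2%. In a neighbour flask charged with 0.048 M of J, the middle row gives a frozen rate constant of 0.880 min⁻¹, which leaves 26.7%, and that neighbour flask holds 29.6% of its J at 1.50 min.

(The numbers were chosen freely; no experiment stands behind them.)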